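# Proposed total synthesis of grantioidinin by demethylative iodocyclisation of a pentamethoxyphenyl ynone

## The problem

Grantioidinin (20) is 5-hydroxy-3,6,7,8,2',5'-hexamethoxyflavone. A benzene ring A is fused to a 4-pyranone ring C, and ring B (2,5-dimethoxyphenyl) hangs on C2 through one single bond. The molecule has no stereocentre, so the whole difficulty lies in the oxygen pattern and in regiochemistry. Ring A is hexasubstituted: C5, C6, C7, C8 and C8a all carry oxygen. Of these five contiguous oxygens, one must become the ring oxygen O1, one the free 5-OH, and three must stay methyl ethers. C3 carries a methoxy group on the pyranone double bond. The classical entry to 3-oxygenated flavones, oxidative cyclisation of a 2'-hydroxychalcone (Algar–Flynn–Oyamada), tends to give aurones when the chalcone carries a 6'-alkoxy group, and a 5-oxygenated target requires exactly that. The compound tolerates little rough handling: rings A and B are electron-rich polyalkoxyarenes that strong oxidants turn into quinones and electrophiles halogenate, hydroxide opens ring C at C2, and hard Lewis acids strip methyl ethers, of which only the 5-OMe is set apart by chelation to the C4 carbonyl. The enabling feature is that O1 and the 5-oxygen are the two ortho oxygens of the aryl ketone at C4. Written both as OMe, ring A becomes a pentamethoxyphenyl group with two equivalent ortho positions. C2=C3 can then come from an alkyne that accepts O1 at C2 and an electrophilic heteroatom at C3 in one event.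

## Retrosynthesis

**20 to 18 (O5–CH3).** The last operation is the removal of one methyl group, so the immediate precursor is the heptamethoxyflavone 18. Carrying the 5-oxygen as OMe keeps ring A symmetric through all earlier steps. A free or specially protected 5-oxygen would break that symmetry and demand regiocontrol in every ring A step. The forward reaction must cleave one of seven methyl ethers; the 5-OMe is the only one that can form a six-membered chelate with the C4 carbonyl.

**18 to 17 to 14 (C3–O).** The C3 methoxy group is traced to the flavonol 17 and from there to the 3-iodoflavone 14. Placing the C3 oxygen before ring closure would mean a chalcone oxidation in the presence of a 6'-alkoxy group, the weak point noted above. Iodine at C3 is a placeholder that the ring closure itself installs. The forward step must turn a hindered alkenyl iodide into an enol oxygen without opening the pyranone. Iodine–magnesium exchange to 15, borate capture to 16 and oxidation do this without hydroxide; a simple methylation follows.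

**14 to 12 (O1–C2 and C3–I).** This is the key disconnection: ring C is opened to the ynone 12. The neighbouring cuts are less attractive. Cutting O1–C8a needs a leaving group on a hexasubstituted ring A. Cutting C4–C4a needs a Friedel–Crafts acylation of a Lewis-acid-labile pentaalkoxyarene. The chosen cut uses an oxygen that is already on the ring as its methyl ether, needs no free phenol, and loses one ring and the halogen in a single step. The forward reaction must close through oxygen at C2 rather than through the 2'-methoxy group of ring B at C3, and must not iodinate ring B.

**12 to 11 to 8 + 9 (C3–C4).** The ynone is taken back to the propargylic alcohol 11 and split at the carbinol–alkyne bond into the aldehyde 8 and the terminal alkyne 9, used as its lithium acetylide 10. This divides the molecule into two aromatic halves of similar size, one of them commercial. Cutting C2–C1' instead would require coupling a terminal aryl ynone, a reactive Michael acceptor. The forward steps are an acetylide addition to a hindered but non-enolisable aldehyde and a mild oxidation of a doubly activated alcohol.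

**8 to 6 (C4a–C4).** The formyl group is removed to give pentamethoxybenzene 6. The arene has a single ring hydrogen flanked by two methoxy groups, so lithiation to 7 is unambiguous. Electrophilic formylation under Lewis acids would put the ethers at risk.

**6 to 5 to 2 to 1 (C–O bonds).** The fifth oxygen is removed to give 1,2,3,5-tetramethoxybenzene 2, whose two equivalent ring hydrogens each sit between two methoxy groups. Directed lithiation to 3, borylation to 4 and oxidation give the phenol 5, and methylation gives 6. Compound 2 is the methyl ether of the inexpensive 3,4,5-trimethoxyphenol 1, which already has three of the five oxygens in place.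

## Roads not taken

**Alternative 1: anodic acylquinone formation and oxa-Michael closure (cut O1–C8a).** The hydroquinone diketone A1, 1-(2,5-dihydroxy-3,4-dimethoxyphenyl)-3-(2,5-dimethoxyphenyl)-2-methoxypropane-1,3-dione, would be oxidised at controlled potential to the acylquinone A2. The enol oxygen of the distal carbonyl would add to the quinone carbon next to the acyl group in a six-membered closure, and tautomerisation would give the 5,8-dihydroxyflavone A3.
- Merits: the 3-methoxy group is present from the start, no C3 functionalisation is needed, and no ether has to be cleaved at the end. Only the unchelated 8-OH of A3 needs methylation to reach 20. In end-game economy this road is better than the chosen one.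
- Weak points: A3 is a 5,8-quinol, electron-richer than A1, and should be oxidised at the electrode more easily than the substrate. Ring B is itself a hydroquinone dimethyl ether and anodically labile. A2 is a strong electrophile that solvent or a second molecule can intercept. A1 needs an α-methoxy-1,3-diketone built on a protected hydroquinone, which costs protecting-group steps.
- Comparison: the chosen plan offers a ring closure of a known substrate class, no redox-labile quinol intermediates and a symmetric ring A from a simple phenol, at the price of two extra steps after the closure.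

**Alternative 2: symmetric tetramethoxybenzyne takes up O1 and C4 together (cut O1–C8a and C4–C4a).** Fluoride (CsF) would release the aryne A5 from the silyl triflate A4. The carboxylate of the acid A6, 3-(2,5-dimethoxyphenyl)-2,3-dimethoxyprop-2-enoic acid, would add through oxygen, and the aryl anion would capture the acyl carbon. The resulting ortho-acyl phenoxide would displace the β-methoxy group by addition–elimination to give A7, which is the same compound as 18.
- Merits: it is the most convergent of the four plans. The aryne is symmetric, so there is no regiochemical question, and the 3-methoxy group is in place. If the key step worked, it would reach 18 without steps 7 to 9 of the chosen route.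
- Weak points: A4 is a hexasubstituted, penta-oxygenated ortho-silyl aryl triflate that needs several steps on an oxidation-prone phenol. Protonation of the aryl anion, which gives a simple aryl ester, competes with acyl transfer. A6 needs its own synthesis. The final demethylation is the same as in the chosen plan.
- Comparison: the chosen plan offers simpler precursors and a ring closure with established behaviour. The steps saved at the end of alternative 2 are likely to be spent on A4.

**Alternative 3: methoxylated polyketide chain folded into rings A and C (cut C4a–C8a and O1–C2).** Mg(OMe)2 would open the 2-pyrone A8 to the open-chain pentacarbonyl ester A9. The C4a methylene would attack the ester carbon in a Claisen closure that creates ring A. On acidic work-up an ortho phenol would condense with the C2 ketone to give the 5,7-dihydroxyflavone A10.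
- Merits: the fully oxygenated ring A is made without any aromatic substitution chemistry. The new ring A is symmetric, so either ortho phenol gives the same flavone. The 3-methoxy group is in place, and A10 needs only the routine selective methylation of the 7-OH to reach 20. After the key step this road is shorter than the chosen one.
- Weak points: A8 carries three α-methoxy carbonyl units and is hardly easier to make than the target. The chain can fold in aldol modes other than the desired Claisen closure. The α-methoxy β-diketone is open to retro-Claisen cleavage by methoxide.
- Comparison: the chosen plan offers predictable regiochemistry at every step and commercial aromatic building blocks.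

Key step: step 7

Assumption: 3,4,5-trimethoxyphenol (1) and 2-ethynyl-1,4-dimethoxybenzene (9) are taken as catalogue compounds; the carbinol 11 is formed racemic, which is of no consequence because its centre is oxidised away in step 6.

## Route

Step 1
Reactants: 1 3,4,5-trimethoxyphenol
Product: 2 1,2,3,5-tetramethoxybenzene
Conditions: MeI, K2CO3, acetone, reflux
Reagents that add atoms: iodomethane, CI
Why: Williamson O-methylation of a phenol; the three aryl methyl ethers are inert, and carbonate in acetone should give O-alkylation only.

Step 2
Reactants: 2 1,2,3,5-tetramethoxybenzene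
Product: 5 2,3,4,6-tetramethoxyphenol, via 2,3,4,6-tetramethoxyphenyllithium 3 (not isolated), via dimethyl 2,3,4,6-tetramethoxyphenylboronate 4 (not isolated)
Conditions: n-BuLi, THF, 0 °C; B(OMe)3, −78 °C → rt; AcOH, 30% aq. H2O2, 0 °C → rt
Reagents that add atoms: hydrogen peroxide, OO
Why: Directed ortho-lithiation; the two ring hydrogens of 2 are equivalent and each lies between two methoxy groups, so only 3 can form. Borate capture and oxidative aryl migration from boron to oxygen (boronate oxidation) in acetic acid should give the phenol without the basic peroxide conditions that endanger an electron-rich phenol.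

Step 3
Reactants: 5 2,3,4,6-tetramethoxyphenol
Product: 6 pentamethoxybenzene
Conditions: MeI, K2CO3, acetone, reflux
Reagents that add atoms: iodomethane, CI
Why: Williamson O-methylation; the flanked phenol is hindered but the electrophile is small, so it should proceed normally.

Step 4
Reactants: 6 pentamethoxybenzene
Product: 8 2,3,4,5,6-pentamethoxybenzaldehyde, via pentamethoxyphenyllithium 7 (not isolated)
Conditions: n-BuLi, TMEDA, THF, 0 °C; DMF, 0 °C → rt; H2O
Reagents that add atoms: N,N-dimethylformamide, CN(C)C=O
Why: Directed ortho-lithiation of the single ring hydrogen, which is flanked by two methoxy groups, followed by formylation with DMF; the hemiaminal salt releases the aldehyde on aqueous quench.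

Step 5
Reactants: 8 2,3,4,5,6-pentamethoxybenzaldehyde; 9 2-ethynyl-1,4-dimethoxybenzene
Product: 11 rac-3-(2,5-dimethoxyphenyl)-1-(2,3,4,5,6-pentamethoxyphenyl)prop-2-yn-1-ol, via lithium (2,5-dimethoxyphenyl)acetylide 10 (not isolated)
Conditions: 9, n-BuLi, THF, −78 °C; then 8, −78 → 0 °C; H2O
Reagents that add atoms: none
Why: 1,2-Addition of a lithium acetylide to a non-enolisable aryl aldehyde; the two ortho methoxy groups slow but should not block the slim sp nucleophile. The new carbinol centre forms racemic without control, which is harmless because step 6 converts it to a carbonyl.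

Step 6
Reactants: 11 rac-3-(2,5-dimethoxyphenyl)-1-(2,3,4,5,6-pentamethoxyphenyl)prop-2-yn-1-ol
Product: 12 3-(2,5-dimethoxyphenyl)-1-(2,3,4,5,6-pentamethoxyphenyl)prop-2-yn-1-one
Conditions: activated MnO2, CH2Cl2, rt
Reagents that add atoms: none
Why: MnO2 oxidation of an alcohol that is both benzylic and propargylic; the reagent should leave the alkyne and both polyalkoxyarenes untouched, and a secondary carbinol cannot be over-oxidised.

Step 7
Reactants: 12 3-(2,5-dimethoxyphenyl)-1-(2,3,4,5,6-pentamethoxyphenyl)prop-2-yn-1-one
Product: 14 2-(2,5-dimethoxyphenyl)-3-iodo-5,6,7,8-tetramethoxychromen-4-one, via O-methyl chromenone oxonium chloride 13 (not isolated)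
Conditions: ICl (1.2 equiv), CH2Cl2, −78 → −20 °C; aq. Na2S2O3 quench while cold
Reagents that add atoms: iodine monochloride, ClI
Why: ICl delivers an iodonium equivalent to the triple bond of 12, and the lone pair of an ortho methoxy oxygen of ring A attacks the activated β-carbon (the future C2) anti to iodine, forming O1–C2 and C3–I and giving the O-methyl oxonium chloride 13; chloride then removes the methyl group by SN2 attack, so chloromethane leaves and the neutral 4-pyranone 14 remains. The closest known reaction type is the ICl-induced demethylative cyclisation of 1-(2-methoxyaryl)alk-2-yn-1-ones to 3-iodochromones. Ring C is the only ring closed, in a 6-endo-dig mode, and no stereocentre is formed. No free phenol is needed, and because the two ortho methoxy groups of the pentamethoxyphenyl ketone are equivalent, either one leads to the same constitution. The step needs regioselectivity for attack at C2 by a ring A oxygen over attack at C3 by the 2'-methoxy oxygen of ring B (a benzofuran-type closure): the ynone carbonyl and the electron-rich ring B both place the positive charge of the iodonium ion on C2, whereas C3 lies α to the carbonyl and is electron-poor. It also needs chemoselectivity against aromatic iodination: ring A has no free position, and ring B should be spared by near-stoichiometric ICl at low temperature with a cold reductive quench.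

Step 8
Reactants: 14 2-(2,5-dimethoxyphenyl)-3-iodo-5,6,7,8-tetramethoxychromen-4-one
Product: 17 2-(2,5-dimethoxyphenyl)-3-hydroxy-5,6,7,8-tetramethoxychromen-4-one, via C3 chloromagnesium flavone 15 (not isolated), via C3 dimethyl boronate 16 (not isolated)
Conditions: iPrMgCl·LiCl, THF, −40 °C; B(OMe)3, −40 → 0 °C; AcOH, 30% aq. H2O2, 0 °C → rt
Reagents that add atoms: hydrogen peroxide, OO
Why: Iodine–magnesium exchange on an alkenyl iodide activated by the adjacent carbonyl should be fast at −40 °C, where addition of the reagent to the vinylogous ester carbonyl is slow. C3-metalated flavones are known to be captured by B(OMe)3 and oxidised to flavonols (boronate oxidation), and acidic peroxide avoids the alkaline cleavage of flavonols.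

Step 9
Reactants: 17 2-(2,5-dimethoxyphenyl)-3-hydroxy-5,6,7,8-tetramethoxychromen-4-one
Product: 18 2-(2,5-dimethoxyphenyl)-3,5,6,7,8-pentamethoxychromen-4-one
Conditions: MeI, K2CO3, acetone, reflux
Reagents that add atoms: iodomethane, CI
Why: Williamson O-methylation of the acidic enolic 3-OH, the only free hydroxyl in 17; carbonate in acetone does not open ring C.

Step 10
Reactants: 18 2-(2,5-dimethoxyphenyl)-3,5,6,7,8-pentamethoxychromen-4-one
Product: 20 grantioidinin (2-(2,5-dimethoxyphenyl)-5-hydroxy-3,6,7,8-tetramethoxychromen-4-one), via C5 dichloroboryl chelate 19 (not isolated)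
Conditions: BCl3 (1.2 equiv), CH2Cl2, −78 → 0 °C; then H2O
Reagents that add atoms: none
Why: Chelation-directed aryl methyl ether cleavage; BCl3 binds the C4 carbonyl and the peri 5-OMe in a six-membered chelate, chloride removes that methyl group, and hydrolysis of 19 frees the hydrogen-bonded 5-OH. The 3-OMe could only form a strained five-membered chelate and the other ethers none, so one equivalent at low temperature should stop at the mono-phenol.

## Compound list

1 | 3,4,5-trimethoxyphenol | COc1cc(O)cc(OC)c1OC | starting material
2 | 1,2,3,5-tetramethoxybenzene | COc1cc(OC)c(OC)c(OC)c1 | intermediate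
3 | 2,3,4,6-tetramethoxyphenyllithium (in situ) | [Li]c1c(OC)cc(OC)c(OC)c1OC | intermediate
4 | dimethyl (2,3,4,6-tetramethoxyphenyl)boronate (in situ) | COB(OC)c1c(OC)cc(OC)c(OC)c1OC | intermediate
5 | 2,3,4,6-tetramethoxyphenol | COc1cc(OC)c(O)c(OC)c1OC | intermediate
6 | pentamethoxybenzene | COc1cc(OC)c(OC)c(OC)c1OC | intermediate
7 | pentamethoxyphenyllithium (in situ) | [Li]c1c(OC)c(OC)c(OC)c(OC)c1OC | intermediate
8 | 2,3,4,5,6-pentamethoxybenzaldehyde | COc1c(OC)c(OC)c(C=O)c(OC)c1OC | intermediate
9 | 2-ethynyl-1,4-dimethoxybenzene | C#Cc1cc(OC)ccc1OC | starting material
10 | lithium (2,5-dimethoxyphenyl)acetylide (in situ) | [Li]C#Cc1cc(OC)ccc1OC | intermediate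
11 | rac-3-(2,5-dimethoxyphenyl)-1-(2,3,4,5,6-pentamethoxyphenyl)prop-2-yn-1-ol (racemic carbinol) | COc1ccc(OC)c(C#CC(O)c2c(OC)c(OC)c(OC)c(OC)c2OC)c1 | intermediate
12 | 3-(2,5-dimethoxyphenyl)-1-(2,3,4,5,6-pentamethoxyphenyl)prop-2-yn-1-one | COc1ccc(OC)c(C#CC(=O)c2c(OC)c(OC)c(OC)c(OC)c2OC)c1 | intermediate
13 | 2-(2,5-dimethoxyphenyl)-3-iodo-5,6,7,8-tetramethoxy-1-methyl-4-oxochromen-1-ium chloride (in situ) | COc1ccc(OC)c(C2=C(I)C(=O)c3c(OC)c(OC)c(OC)c(OC)c3[O+]2C)c1.[Cl-] | intermediate
14 | 2-(2,5-dimethoxyphenyl)-3-iodo-5,6,7,8-tetramethoxychromen-4-one | COc1ccc(OC)c(-c2oc3c(OC)c(OC)c(OC)c(OC)c3c(=O)c2I)c1 | intermediate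
15 | chloro[2-(2,5-dimethoxyphenyl)-5,6,7,8-tetramethoxy-4-oxochromen-3-yl]magnesium (in situ) | COc1ccc(OC)c(-c2oc3c(OC)c(OC)c(OC)c(OC)c3c(=O)c2[Mg]Cl)c1 | intermediate
16 | dimethyl [2-(2,5-dimethoxyphenyl)-5,6,7,8-tetramethoxy-4-oxochromen-3-yl]boronate (in situ) | COc1ccc(OC)c(-c2oc3c(OC)c(OC)c(OC)c(OC)c3c(=O)c2B(OC)OC)c1 | intermediate
17 | 2-(2,5-dimethoxyphenyl)-3-hydroxy-5,6,7,8-tetramethoxychromen-4-one | COc1ccc(OC)c(-c2oc3c(OC)c(OC)c(OC)c(OC)c3c(=O)c2O)c1 | intermediate
18 | 2-(2,5-dimethoxyphenyl)-3,5,6,7,8-pentamethoxychromen-4-one | COc1ccc(OC)c(-c2oc3c(OC)c(OC)c(OC)c(OC)c3c(=O)c2OC)c1 | intermediate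
19 | 5-(dichloroboryloxy)-2-(2,5-dimethoxyphenyl)-3,6,7,8-tetramethoxychromen-4-one (in situ) | COc1ccc(OC)c(-c2oc3c(OC)c(OC)c(OC)c(OB(Cl)Cl)c3c(=O)c2OC)c1 | intermediate
20 | grantioidinin, 2-(2,5-dimethoxyphenyl)-5-hydroxy-3,6,7,8-tetramethoxychromen-4-one | COc1ccc(OC)c(-c2oc3c(OC)c(OC)c(OC)c(O)c3c(=O)c2OC)c1 | target

## Step count and risk

Total step count: 10. Longest linear sequence: 10 steps (1 to 20); the alkyne 9 enters in step 5 as a purchased compound.

**Step 7 (key step).** The most likely failure is electrophilic iodination of ring B, in the substrate or in the product, running alongside the cyclisation. Closure through the ring B methoxy oxygen onto C3 or incomplete dealkylation of the oxonium ion are less likely. All three stem from iodine monochloride being both the activator and an aromatic iodinating agent. The fallback sets out from 12 and needs no electrophilic halogen. One equivalent of BCl3 in CH2Cl2 at low temperature cleaves one of the two equivalent ortho methoxy groups by chelation to the ynone carbonyl, giving 3-(2,5-dimethoxyphenyl)-1-(2-hydroxy-3,4,5,6-tetramethoxyphenyl)prop-2-yn-1-one F1. Diethylamine in ethanol adds to the ynone, and the phenol closes the six-membered ring by addition–elimination to give 2-(2,5-dimethoxyphenyl)-5,6,7,8-tetramethoxychromen-4-one F2. Deprotonation of F2 at C3 with LDA in THF at −78 °C, capture with B(OMe)3 and oxidation with H2O2 in acetic acid then install the C3 hydroxyl. The fallback comes back to the route at 17.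

**Step 8.** The most likely failure is protonation of the C3 magnesium species before the borate captures it, a net reductive loss of iodine. Addition of the exchange reagent to the C4 carbonyl is the second risk. The fallback sets out from 14 and avoids a carbanion altogether: copper-catalysed Ullmann-type etherification with methanol (CuI, 3,4,7,8-tetramethyl-1,10-phenanthroline, Cs2CO3, MeOH/toluene, 100 °C) would replace iodine by methoxy directly. It comes back to the route at 18, bypassing 17, and makes no new compound (entry F0).

**Step 10.** The most likely failure is over-demethylation, that is loss of the 3-OMe, which can also chelate, or of the 6-OMe next to the boron-bound oxygen. The fallback sets out from 17 and reverses the order of the last two operations, so that no 3-methoxy group is present when the Lewis acid is used. Excess BCl3 converts 17 into 2-(2,5-dimethoxyphenyl)-3,5-dihydroxy-6,7,8-trimethoxychromen-4-one F3. One equivalent of MeI with K2CO3 in acetone then methylates the 3-OH and leaves the strongly chelated, least reactive 5-OH. The fallback comes back to the route at 20.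

**Step 2.** The most likely failure is over-oxidation of the very electron-rich phenol by peroxide during the boronate oxidation, or incomplete capture of the hindered aryllithium by the borate. The fallback sets out from 2 and introduces the oxygen through a carbonyl group. Vilsmeier–Haack formylation (POCl3, DMF) gives 2,3,4,6-tetramethoxybenzaldehyde F4. Baeyer–Villiger oxidation with mCPBA in CH2Cl2 gives 2,3,4,6-tetramethoxyphenyl formate F5, and hydrolysis with NaOH in aqueous methanol followed by acidification releases the phenol. The fallback comes back to the route at 5.

## Further compounds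

F1 | step 7 | 3-(2,5-dimethoxyphenyl)-1-(2-hydroxy-3,4,5,6-tetramethoxyphenyl)prop-2-yn-1-one | COc1ccc(OC)c(C#CC(=O)c2c(O)c(OC)c(OC)c(OC)c2OC)c1
F2 | step 7 | 2-(2,5-dimethoxyphenyl)-5,6,7,8-tetramethoxychromen-4-one | COc1ccc(OC)c(-c2cc(=O)c3c(OC)c(OC)c(OC)c(OC)c3o2)c1
F0 | step 8 | none | none
F3 | step 10 | 2-(2,5-dimethoxyphenyl)-3,5-dihydroxy-6,7,8-trimethoxychromen-4-one | COc1ccc(OC)c(-c2oc3c(OC)c(OC)c(OC)c(O)c3c(=O)c2O)c1
F4 | step 2 | 2,3,4,6-tetramethoxybenzaldehyde | COc1cc(OC)c(C=O)c(OC)c1OC
F5 | step 2 | 2,3,4,6-tetramethoxyphenyl formate | COc1cc(OC)c(OC=O)c(OC)c1OC
A1 | alternative 1 | 1-(2,5-dihydroxy-3,4-dimethoxyphenyl)-3-(2,5-dimethoxyphenyl)-2-methoxypropane-1,3-dione | COc1ccc(OC)c(C(=O)C(OC)C(=O)c2cc(O)c(OC)c(OC)c2O)c1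
A2 | alternative 1 | 2-[3-(2,5-dimethoxyphenyl)-2-methoxy-3-oxopropanoyl]-5,6-dimethoxy-1,4-benzoquinone | COc1ccc(OC)c(C(=O)C(OC)C(=O)C2=CC(=O)C(OC)=C(OC)C2=O)c1
A3 | alternative 1 | 2-(2,5-dimethoxyphenyl)-5,8-dihydroxy-3,6,7-trimethoxychromen-4-one | COc1ccc(OC)c(-c2oc3c(O)c(OC)c(OC)c(O)c3c(=O)c2OC)c1
A4 | alternative 2 | 2,3,4,5-tetramethoxy-6-(trimethylsilyl)phenyl trifluoromethanesulfonate | COc1c(OC)c(OC)c(OC)c([Si](C)(C)C)c1OS(=O)(=O)C(F)(F)F
A5 | alternative 2 | 3,4,5,6-tetramethoxybenzyne | COC1=C(OC)C(OC)=C(OC)C#C1
A6 | alternative 2 | 3-(2,5-dimethoxyphenyl)-2,3-dimethoxyprop-2-enoic acid (either alkene geometry) | COC(C(=O)O)=C(OC)c1cc(OC)ccc1OC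
A7 | alternative 2 | 2-(2,5-dimethoxyphenyl)-3,5,6,7,8-pentamethoxychromen-4-one | COc1ccc(OC)c(-c2oc3c(OC)c(OC)c(OC)c(OC)c3c(=O)c2OC)c1
A8 | alternative 3 | 6-[4-(2,5-dimethoxyphenyl)-3-methoxy-2,4-dioxobutyl]-4-hydroxy-3,5-dimethoxypyran-2-one | COc1ccc(OC)c(C(=O)C(OC)C(=O)Cc2oc(=O)c(OC)c(O)c2OC)c1
A9 | alternative 3 | methyl 9-(2,5-dimethoxyphenyl)-2,4,8-trimethoxy-3,5,7,9-tetraoxononanoate | COc1ccc(OC)c(C(=O)C(OC)C(=O)CC(=O)C(OC)C(=O)C(OC)C(=O)OC)c1
A10 | alternative 3 | 2-(2,5-dimethoxyphenyl)-5,7-dihydroxy-3,6,8-trimethoxychromen-4-one | COc1ccc(OC)c(-c2oc3c(OC)c(O)c(OC)c(O)c3c(=O)c2OC)c1
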